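Z at the end is what I had to foretell, for two new flasks that differ in their charge of J and in their time.

| setting | north-east | south | noon | dawn |
|---|---|---|---|---|
| J | 5.3 mM | 7.7 mM | 12 mM | 6.0 mM |
| temperature | 95 °C | 106 °C | 100 °C | 100 °C |
| remark | run made earlier | run made earlier |  |  |
| time |  |  | 3.0 h | 0.80 h |

| run | time / h | Z / % |
|---|---|---|
| north-east | 0.250 | 21 |
| north-east | 0.417 | 30 |
| north-east | 0.833 | 43 |
| north-east | 1.50 | 49 |
| north-east | 3.00 | 51 |
| south | 0.250 | 39 |
| south | 0.833 | 49 |
| south | 1.33 | 50 |
| south | 2.00 | 53 |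
| south | 3.00 | 54 |

(scatter of a reading: 2 percentage points)

- which of the two ends with the higher amount of Z, in percent of the J charged ("neither" if they lie within 2 percentage points) (noon / dawn / neither)
- Z at the end, in percent of the J charged, noon
- Z at the end, in percent of the J charged, dawn

- a reading or a percentage of Z counts all its forms, free or not

The runs end near 51% and 54%, but they raised J and temperature together, so that likeness may hide two opposed effects. So I reckoned with what is lost, not with what is made, and I supposed that the losing path takes two molecules and grows with the charge. The last readings give lost over made, per mM charged, as 0.181 mM⁻¹ at 95 °C and 0.111 mM⁻¹ at 106 °C, both with the scatter of their readings. On a logarithmic line between them I took 0.145 mM⁻¹ at 100 °C as the J lost per J made into Z, per mM charged, a selectivity factor.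

Z at the end is then one part in one plus this factor times the charge, which gave 36.5% for noon and a plateau of 53.5% for dawn. The first readings give rate constants of 2.12 h⁻¹ and 5.12 h⁻¹, and the same line gave 3.17 h⁻¹. So dawn still had 7.93% of its rise to come, and I expected 49.3%, higher than noon.

The forecast differed: noon ahead, with 53% for noon and 48% for dawn, though it warned that “a bimolecular path could shift it either way”.

The flasks gave dawn ahead, with 38.4% for noon and 47.9% for dawn.

    J → Z (k = 5.00 × 10⁻⁴ s⁻¹, Ea = 112 kJ mol⁻¹)
    2 J ⇌ L (K = 2000 M⁻¹, k = 0.0240 M⁻¹ s⁻¹, Ea = 81.0 kJ mol⁻¹, ΔH = −39.0 kJ mol⁻¹)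
    J + Z → X (k = 0.0600 M⁻¹ s⁻¹, Ea = 74.0 kJ mol⁻¹)
    E ⇌ Z, rate k4*(cs4 - [Z]) while solid is left; crystals form when [Z] > cs4 (solubility = 5.10 mM, k = 0.00210 s⁻¹)
    (constants at 100 °C)

Noon's end corresponds to a factor of 0.134 mM⁻¹, against my 0.145 mM⁻¹, and its lost J stood as 26.2% L and 35.0% X. For a repeat of noon at 125 °C, the same line, carried on from 100 °C, gave a factor of 0.0471 mM⁻¹, so I reckoned Z at 63.9%. That flask ended, in percent of the J charged, with 0.11% of J left and 62.6% of Z, all forms counted, crystals E among them at 19.9%.

Readings and results are simulated from invented constants; the scatter is artificial.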